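**Assumptions (one line each)**
- The target has no stereocentres, so there is no enantiomer to control; the only stereo-element in the route is the E-alkene of chalcone 14, which is consumed in step 12.
- The aryl sulfates are drawn as free acids as in the target SMILES but are handled as Na⁺ or Et₃NH⁺ salts; the free-acid form is obtained by cold H⁺ ion exchange at the end.

## Retrosynthetic overview
1. Target 18 ⇐ hydrogenolysis of the 3'-O-benzyl ether ⇐ tri-O-sulfation of 3'-O-benzylrhamnetin 16 (3,5,4'-triol). The sulfate pattern is fixed by protecting groups: Bn at 3', MOM at 5 and 4'.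
2. Flavonol 15 ⇐ Algar–Flynn–Oyamada cyclisation of 2'-hydroxychalcone 14 ⇐ Claisen–Schmidt coupling of A-ring acetophenone 7 (16 heavy atoms) with B-ring aldehyde 13 (20 heavy atoms).
3. A-ring 7 ⇐ resorcinol: bis-MOM, Ir C–H borylation/oxidation (third oxygen), O-methylation, directed lithiation/acetylation, release of one MOM.
4. B-ring 13 ⇐ 4-bromophenol: ortho-formylation, MOM, Baeyer–Villiger (second oxygen), benzylation, Br/Li exchange–formylation.
5. Ring order: the A and B benzene rings come from the starting materials; only the pyranone C ring is built (step 12), after the fragment union.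

## Branch A (A-ring acetophenone)

**Step 1**
Reactants: 1 resorcinol
Product: 2 1,3-bis(methoxymethoxy)benzene
Conditions: MOMCl (2.4 equiv), i-Pr₂NEt, CH₂Cl₂, 0 °C → rt
Reagents that add atoms: chloromethyl methyl ether, COCCl
Why: Simple O-alkylation of both phenols (Williamson-type acetal formation) gives a base-stable, ortho-directing protecting group.

**Step 2**
Reactants: 2
Product: 3 3,5-bis(methoxymethoxy)phenol
Conditions: [Ir(OMe)(cod)]₂ (1 mol%), dtbpy (2 mol%), B₂pin₂, THF, 80 °C; then one-pot 30% H₂O₂, aq NaOH, 0 °C → rt; neutralise to pH ~6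
Reagents that add atoms: hydrogen peroxide, OO (supplies the phenolic O; B₂pin₂, CC1(C)OB(OC1(C)C)B1OC(C)(C)C(C)(C)O1, is transient and leaves no atoms)
Why: Sterically controlled Ir-catalysed C–H borylation picks C5, the only C–H with no ortho substituent, and basic peroxide oxidation of the aryl boronate gives the phenol without touching the MOM ethers.

**Step 3**
Reactants: 3
Product: 4 1-methoxy-3,5-bis(methoxymethoxy)benzene
Conditions: MeI, K₂CO₃, acetone, reflux
Reagents that add atoms: iodomethane, CI
Why: Williamson methylation of the only free phenol installs the future 7-OMe.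

**Step 4**
Reactants: 4; 5 N-methoxy-N-methylacetamide
Product: 6 1-[4-methoxy-2,6-bis(methoxymethoxy)phenyl]ethanone
Conditions: n-BuLi (1.1 equiv), TMEDA, THF, 0 °C, 1 h; then 5, −78 °C → 0 °C; aq NH₄Cl
Reagents that add atoms: none beyond reactant 5 (CC(=O)N(C)OC), which supplies the acetyl group
Why: Directed ortho-metalation goes to the position flanked by two OMOM groups (stronger directors than OMe), and the Weinreb amide's chelated tetrahedral intermediate stops at the ketone.

**Step 5**
Reactants: 6
Product: 7 1-[2-hydroxy-4-methoxy-6-(methoxymethoxy)phenyl]ethanone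
Conditions: I₂ (10 mol%), MeOH, rt, monitored by TLC and stopped at mono-cleavage; aq Na₂S₂O₃
Reagents that add atoms: none
Why: Carbonyl-assisted acetal solvolysis removes one ortho MOM, and the resulting chelated phenol ties up the carbonyl so the second MOM reacts much more slowly; any over-deprotected diol can be recycled with 1 equiv MOMCl.

## Branch B (B-ring aldehyde)

**Step 6**
Reactants: 8 4-bromophenol
Product: 9 5-bromo-2-hydroxybenzaldehyde
Conditions: (CH₂O)ₙ, MgCl₂, Et₃N, MeCN, reflux
Reagents that add atoms: paraformaldehyde (formaldehyde, C=O)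
Why: Mg-phenoxide-directed ortho-formylation (Casnati–Skattebøl) is exclusively ortho, and the para position is blocked by Br.

**Step 7**
Reactants: 9
Product: 10 5-bromo-2-(methoxymethoxy)benzaldehyde
Conditions: MOMCl, i-Pr₂NEt, CH₂Cl₂, 0 °C → rt
Reagents that add atoms: chloromethyl methyl ether, COCCl
Why: O-alkylation masks the phenol that will become the 4'-oxygen with an acid-labile group.

**Step 8**
Reactants: 10
Product: 11 5-bromo-2-(methoxymethoxy)phenol
Conditions: mCPBA, NaHCO₃, CH₂Cl₂, rt; then K₂CO₃, MeOH, rt (one pot)
Reagents that add atoms: mCPBA, OOC(=O)c1cccc(Cl)c1 (supplies the new phenolic O; the formyl carbon leaves as formate)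
Why: Baeyer–Villiger oxidation of an ortho-alkoxybenzaldehyde proceeds with aryl migration to the aryl formate, which is methanolysed to the phenol; bicarbonate buffering protects the MOM ether.

**Step 9**
Reactants: 11
Product: 12 2-(benzyloxy)-4-bromo-1-(methoxymethoxy)benzene
Conditions: BnBr, K₂CO₃, DMF, rt
Reagents that add atoms: benzyl bromide, BrCc1ccccc1
Why: Williamson benzylation places the hydrogenolysis-labile group on the oxygen that becomes the free 3'-OH, making it orthogonal to the MOM groups.

**Step 10**
Reactants: 12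
Product: 13 3-(benzyloxy)-4-(methoxymethoxy)benzaldehyde
Conditions: n-BuLi (1.05 equiv), THF, −78 °C, 15 min; DMF, −78 → 0 °C; aq NH₄Cl
Reagents that add atoms: N,N-dimethylformamide, CN(C)C=O
Why: Br/Li exchange at −78 °C is faster than any ortho- or benzylic deprotonation, and DMF traps the aryllithium as the aldehyde (Bouveault formylation) para to OMOM.

## Fragment union and endgame

**Step 11**
Reactants: 7; 13
Product: 14 (E)-3-[3-(benzyloxy)-4-(methoxymethoxy)phenyl]-1-[2-hydroxy-4-methoxy-6-(methoxymethoxy)phenyl]prop-2-en-1-one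
Conditions: KOH (50% aq, excess), EtOH, rt, 36–48 h; acidify to pH ~5 with cold AcOH
Reagents that add atoms: none
Why: Claisen–Schmidt aldol condensation of the methyl ketone with the non-enolisable aldehyde gives the thermodynamically favoured E-enone; MOM and Bn ethers are base-stable.

**Step 12**
Reactants: 14
Product: 15 2-[3-(benzyloxy)-4-(methoxymethoxy)phenyl]-3-hydroxy-7-methoxy-5-(methoxymethoxy)-4H-chromen-4-one
Conditions: 30% H₂O₂, 2 M aq NaOH, MeOH/THF, 0 °C → rt; AcOH to pH 5
Reagents that add atoms: hydrogen peroxide, OO (supplies the 3-OH oxygen)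
Why: Algar–Flynn–Oyamada reaction: the 2'-phenoxide closes onto the β-carbon with peroxide oxidation at Cα, and the dihydroflavonol is oxidised in situ to the flavonol.

**Step 13**
Reactants: 15
Product: 16 2-[3-(benzyloxy)-4-hydroxyphenyl]-3,5-dihydroxy-7-methoxy-4H-chromen-4-one (3'-O-benzylrhamnetin)
Conditions: 3 M aq HCl, MeOH/THF, 55 °C, 3 h
Reagents that add atoms: none
Why: Acidic acetal hydrolysis removes both MOM groups while the benzyl and methyl ethers survive, leaving exactly the three hydroxyls (3, 5, 4') that are to be sulfated.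

**Step 14**
Reactants: 16
Product: 17 3'-O-benzylrhamnetin 3,5,4'-tri-O-sulfate (isolated as the trisodium salt)
Conditions: SO₃·NEt₃ (≥8 equiv per OH), DMA, 65 °C, 24–48 h (or SO₃·NMe₃/Et₃N, MeCN, microwave 100 °C); NaOAc exchange; Sephadex LH-20 or C18
Reagents that add atoms: sulfur trioxide–triethylamine complex, CC[N+](CC)(CC)S(=O)(=O)[O-]
Why: Exhaustive O-sulfonation with a large excess of amine–SO₃ complex and heat drives even the chelated 5-OH to the sulfate monoester; the benzyl ether is inert.

**Step 15**
Reactants: 17
Product: 18 rhamnetin 3,5,4'-tri-O-sulfate (target)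
Conditions: H₂ (1 atm), 10% Pd/C, MeOH/H₂O (4:1), trace NaHCO₃, rt; filter; Dowex 50W (H⁺), 0 °C, lyophilise if the free acid is needed
Reagents that add atoms: none
Why: Catalytic hydrogenolysis cleaves only the benzyl C–O bond under neutral conditions, which anionic aryl sulfate salts and the flavonol C2=C3 bond tolerate, exposing the 3'-OH.

## Compound list
1 | resorcinol | Oc1cccc(O)c1 | starting material
2 | 1,3-bis(methoxymethoxy)benzene | COCOc1cccc(OCOC)c1 | intermediate
3 | 3,5-bis(methoxymethoxy)phenol | COCOc1cc(O)cc(OCOC)c1 | intermediate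
4 | 1-methoxy-3,5-bis(methoxymethoxy)benzene | COCOc1cc(OC)cc(OCOC)c1 | intermediate
5 | N-methoxy-N-methylacetamide | CC(=O)N(C)OC | starting material
6 | 1-[4-methoxy-2,6-bis(methoxymethoxy)phenyl]ethanone | CC(=O)c1c(OCOC)cc(OC)cc1OCOC | intermediate
7 | 1-[2-hydroxy-4-methoxy-6-(methoxymethoxy)phenyl]ethanone | CC(=O)c1c(O)cc(OC)cc1OCOC | intermediate
8 | 4-bromophenol | Oc1ccc(Br)cc1 | starting material
9 | 5-bromo-2-hydroxybenzaldehyde | O=Cc1cc(Br)ccc1O | intermediate
10 | 5-bromo-2-(methoxymethoxy)benzaldehyde | COCOc1ccc(Br)cc1C=O | intermediate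
11 | 5-bromo-2-(methoxymethoxy)phenol | COCOc1ccc(Br)cc1O | intermediate
12 | 2-(benzyloxy)-4-bromo-1-(methoxymethoxy)benzene | COCOc1ccc(Br)cc1OCc1ccccc1 | intermediate
13 | 3-(benzyloxy)-4-(methoxymethoxy)benzaldehyde | COCOc1ccc(C=O)cc1OCc1ccccc1 | intermediate
14 | (E)-2'-hydroxy-4'-methoxy-6',4-bis(methoxymethoxy)-3-benzyloxychalcone | COCOc1ccc(/C=C/C(=O)c2c(O)cc(OC)cc2OCOC)cc1OCc1ccccc1 | intermediate
15 | 3'-O-benzyl-5,4'-di-O-MOM-rhamnetin | COCOc1ccc(-c2oc3cc(OC)cc(OCOC)c3c(=O)c2O)cc1OCc1ccccc1 | intermediate
16 | 3'-O-benzylrhamnetin | COc1cc(O)c2c(=O)c(O)c(-c3ccc(O)c(OCc4ccccc4)c3)oc2c1 | intermediate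
17 | 3'-O-benzylrhamnetin 3,5,4'-tri-O-sulfate | COc1cc(OS(=O)(=O)O)c2c(=O)c(OS(=O)(=O)O)c(-c3ccc(OS(=O)(=O)O)c(OCc4ccccc4)c3)oc2c1 | intermediate
18 | rhamnetin 3,5,4'-tri-O-sulfate | COc1cc(OS(=O)(=O)O)c2c(=O)c(OS(=O)(=O)O)c(-c3ccc(OS(=O)(=O)O)c(O)c3)oc2c1 | target

## Summary
**Total steps:** 15 (branch A: steps 1–5; branch B: steps 6–10; union and endgame: steps 11–15).
**Longest linear sequence:** 10 steps (steps 1–5 or 6–10, then 11–15).

**Three steps most likely to fail**
1. **Step 12 (AFO cyclisation).** 6'-Alkoxy-2'-hydroxychalcones can divert to aurones or stall at the dihydroflavonol. Fallback: build the C ring as the flavone by oxidative cyclisation of 14, then introduce the 3-OH separately by C3-lithiation (LDA), B(OMe)₃ and H₂O₂, or by DMDO epoxidation and ring opening.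
2. **Step 14 (sulfation of the chelated 5-OH).** The reaction may stop at the 3,4'-disulfate. Fallback: install all three sulfates as neutral 2,2,2-trichloroethyl sulfate diesters using TCE chlorosulfate with Et₃N/DMAP, which are chromatographable and use a much stronger electrophile. Pd/C with HCO₂NH₄ then removes the TCE groups and the benzyl ether in one operation.
3. **Step 4 (lithiation/acetylation).** Risks are partial lithiation between OMOM and OMe, and enolisation of the Weinreb amide by the hindered aryllithium. Fallback: reverse the order. Lithiate and acetylate 2 at its single doubly activated C2 first, then introduce the third oxygen by Ir borylation/oxidation para to the acetyl group (the only unhindered C–H) and methylate it.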